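The oxane ring (O1, C2, C3, C4, C5, C6) is not closed directly: it is grown from an oxolane by one atom. The feature used is the O1–C2(CH3)2–C3(Br) unit, an ether oxygen on a tertiary carbon next to the brominated carbon. A 2-(2-hydroxypropan-2-yl)oxolane ionises with oxygen participation to a bicyclic oxiranium ion, and bromide opens it at the ring-fusion carbon with inversion, creating C3–Br and the six-membered ring in one operation. The precursor comes from (−)-α-bisabolol (C6 and C1' bought) by catalyst-controlled double epoxidation; the cyclohexane halogens are then relayed by neighbouring-group steps.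

Key step: step 2

Remark: locants are O1, C2 (CMe2), C3 (CHBr), C6 for the oxane and C1', C3' (CH), C4' (CMe) for the cyclohexane; (−)-α-bisabolol is taken as the (S,S) isomer, and the D-fructose-derived Shi ketone is assumed to show its usual facial preference on both trisubstituted alkenes.

Step 1
Reactants: 1 (−)-α-bisabolol
Product: 3 2-[(2S,5S)-5-methyl-5-[(1R,3S,6S)-6-methyl-7-oxabicyclo[4.1.0]heptan-3-yl]oxolan-2-yl]propan-2-ol, via bis-epoxide 2 (not isolated)
Conditions: D-fructose-derived Shi ketone (30 mol%), KHSO5 (as Oxone, 2KHSO5·KHSO4·K2SO4), K2CO3, Bu4NHSO4 (cat.), Na2B4O7/Na2EDTA buffer, MeCN–CH2(OMe)2, 0 °C; then crude, KOtBu (20 mol%), THF, 0 → 23 °C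
Reagents that add atoms: potassium peroxymonosulfate KHSO5, [K+].[O-]S(=O)(=O)OO
Why: Shi asymmetric epoxidation (chiral dioxirane, spiro transition state) oxidises both trisubstituted alkenes under catalyst control, giving the (R) side-chain epoxide and the ring epoxide anti to the C1' substituent, and the C7 alkoxide then opens the side-chain epoxide 5-exo-tet at its secondary carbon with inversion, which sets the oxolane CH as (S), trans to the cyclohexyl group.

Step 2
Reactants: 3 oxolane carbinol epoxide
Product: 7 (1R,2R,5S)-2-bromo-5-[(2S,5R)-5-bromo-2,6,6-trimethyloxan-2-yl]-2-methylcyclohexan-1-ol, via bromohydrin carbinol 4 (not isolated), via oxiranium bromide 5 (not isolated), via oxolane tertiary bromide 6 (not isolated)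
Conditions: HBr (anhydrous, 2.3 equiv), 4 Å MS, CH2Cl2, −78 → −20 °C; then ZnBr2 (10 mol%), 0 → 23 °C
Reagents that add atoms: hydrogen bromide, Br
Why: HBr first opens the ring epoxide at its tertiary carbon C4' from the face opposite to oxygen (Markovnikov and trans-diaxial, Fürst–Plattner), setting C4'–Br cis and C3'–OH trans to the side chain (4); the tertiary carbinol then ionises with participation of the antiperiplanar oxolane oxygen to the 1-oxoniabicyclo[3.1.0]hexane ion 5, and bromide cleaves its inner O–CH bond by SN2 to give the oxane. The closest known reaction type is the oxiranium-mediated ring expansion of 2-(1-sulfonyloxyalkyl)oxolanes to 3-substituted oxanes, and in reverse the ring contraction seen when 3-hydroxy-2,2-dimethyloxanes are activated. The O1–C2 bond forms by 3-exo-tet closure, which at the same time closes the six-membered perimeter O1–C2–C3–C4–C5–C6, and cleavage of the old O–C3 bond deletes the five-membered ring. C3 (R) arises by inversion of the (S) oxolane carbon set in step 1, so bromine ends trans to the cyclohexyl group and equatorial, while C6 is untouched. The step needs bromide to end on the secondary ring-fusion carbon although the tertiary carbon is attacked faster: the kinetic tertiary bromide 6 should re-ionise readily through 5 (ZnBr2), whereas the secondary bromide of the strain-free oxane with its tertiary ether should not, so 7 is expected to be the sink. Near-stoichiometric HBr and a short reaction time should spare the secondary hydroxyl and the tertiary ether bonds.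

Step 3
Reactants: 7 bromooxane bromohydrin
Product: 10 (3R,6S)-3-bromo-6-[(1S,3R,4R)-4-bromo-3-chloro-4-methylcyclohexyl]-2,2,6-trimethyloxane, via chlorosulfite 8 (not isolated), via bromonium chloride 9 (not isolated)
Conditions: SOCl2, pyridine, CH2Cl2, −20 → 23 °C
Reagents that add atoms: thionyl chloride, O=S(Cl)Cl
Why: The chlorosulfite of the axial C3' hydroxyl ionises with participation of the antiperiplanar axial C4' bromine (classical conversion of a β-bromo alcohol into a bromochloride with retention via a bromonium ion), and chloride opens bromonium 9 trans-diaxially at C3' (Fürst–Plattner) to give the (3'R,4'R) diaxial isomer; any capture at C4' gives 11 directly and is carried forward.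

Step 4
Reactants: 10 diaxial 4'-bromo-3'-chloro isomer
Product: 11 caespitane
Conditions: PhCl, 130 °C (sealed tube), NaHCO3 (solid, trace)
Reagents that add atoms: none
Why: Thermal diaxial-to-diequatorial interchange of vicinal trans halogens (dyotropic rearrangement, as in the classical mutarotation of 5α,6β-dihalo steroids): bromine shifts from C4' to C3' across the upper face while chlorine shifts from C3' to C4' across the lower face, both carbons invert, and the all-equatorial (1'S,3'S,4'S) secondary bromide and tertiary chloride should result and persist because it lacks an antiperiplanar neighbouring halogen.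

Compound list
1 | (−)-α-bisabolol, (2S)-6-methyl-2-[(1S)-4-methylcyclohex-3-en-1-yl]hept-5-en-2-ol | O[C@@](C)(CCC=C(C)C)[C@@H]1CC=C(C)CC1 | starting material
2 | bis-epoxide, (2S)-4-[(2R)-3,3-dimethyloxiran-2-yl]-2-[(1R,3S,6S)-6-methyl-7-oxabicyclo[4.1.0]heptan-3-yl]butan-2-ol | O[C@@](C)(CC[C@H]1OC1(C)C)[C@H]2CC[C@]3(C)O[C@@H]3C2 | intermediate
3 | oxolane carbinol epoxide, 2-[(2S,5S)-5-methyl-5-[(1R,3S,6S)-6-methyl-7-oxabicyclo[4.1.0]heptan-3-yl]oxolan-2-yl]propan-2-ol | CC(C)(O)[C@@H]1CC[C@@](C)([C@H]2CC[C@]3(C)O[C@@H]3C2)O1 | intermediate
4 | bromohydrin carbinol, (1R,2R,5S)-2-bromo-5-[(2S,5S)-5-(2-hydroxypropan-2-yl)-2-methyloxolan-2-yl]-2-methylcyclohexan-1-ol | CC(C)(O)[C@@H]1CC[C@@](C)([C@H]2CC[C@@](C)(Br)[C@H](O)C2)O1 | intermediate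
5 | oxiranium bromide, 1-oxoniabicyclo[3.1.0]hexane ion in which the ether oxygen of 4 bridges the former carbinol carbon and the oxolane CH, bromide counter-ion | CC1(C)[C@@H]2CC[C@@](C)([C@H]3CC[C@@](C)(Br)[C@H](O)C3)[O+]12.[Br-] | intermediate
6 | oxolane tertiary bromide, (1R,2R,5S)-2-bromo-5-[(2S,5S)-5-(2-bromopropan-2-yl)-2-methyloxolan-2-yl]-2-methylcyclohexan-1-ol | CC(C)(Br)[C@@H]1CC[C@@](C)([C@H]2CC[C@@](C)(Br)[C@H](O)C2)O1 | intermediate
7 | bromooxane bromohydrin, (1R,2R,5S)-2-bromo-5-[(2S,5R)-5-bromo-2,6,6-trimethyloxan-2-yl]-2-methylcyclohexan-1-ol | CC1(C)O[C@](C)([C@H]2CC[C@@](C)(Br)[C@H](O)C2)CC[C@H]1Br | intermediate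
8 | chlorosulfite of 7 at the C3' oxygen | CC1(C)O[C@](C)([C@H]2CC[C@@](C)(Br)[C@H](OS(Cl)=O)C2)CC[C@H]1Br | intermediate
9 | bromonium chloride, bromine bridging C3' and C4' on the face cis to the oxanyl group | CC1(C)O[C@](C)([C@H]2CC[C@@]3(C)[Br+][C@H]3C2)CC[C@H]1Br.[Cl-] | intermediate
10 | diaxial isomer, (3R,6S)-3-bromo-6-[(1S,3R,4R)-4-bromo-3-chloro-4-methylcyclohexyl]-2,2,6-trimethyloxane | CC1(C)O[C@](C)([C@H]2CC[C@@](C)(Br)[C@H](Cl)C2)CC[C@H]1Br | intermediate
11 | caespitane, (3R,6S)-3-bromo-6-[(1S,3S,4S)-3-bromo-4-chloro-4-methylcyclohexyl]-2,2,6-trimethyloxane | CC1(C)O[C@](C)([C@H]2CC[C@](C)(Cl)[C@@H](Br)C2)CC[C@H]1Br | target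

Total step count: 4. Longest linear sequence: 4 steps from (−)-α-bisabolol.

Steps most likely to fail

Step 2. The oxiranium ion may be captured only at its tertiary carbon, or acid may cleave the tertiary ether bonds, so that the material stays at the oxolane stage or the skeleton unravels. The fallback sets out from 1 and comes back at 7. Direct 6-endo bromoetherification of the side-chain alkene by the C7 hydroxyl with 2,4,4,6-tetrabromocyclohexa-2,5-dienone (MeNO2, 0 °C, chair transition state with cyclohexenyl and bromine equatorial) should give the bromooxane alkene F1 after removal of the oxolane regioisomer and the C3 epimer. Shi epoxidation of the remaining ring alkene should then give the bromooxane epoxide F2, and HBr (1 equiv, CH2Cl2, −78 °C) should open F2 diaxially to 7.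

Step 4. The halogen interchange may be too slow below the temperature at which the tertiary halides lose HX, so that dehydrohalogenation competes. The fallback sets out from 7 and comes back at 11. The mesylate F3 (MsCl, Et3N, CH2Cl2, 0 °C) is ionised in (CF3)2CHOH–CH2Cl2 with Et4NCl. The bromonium ion formed with anchimeric assistance should be captured by chloride at the tertiary carbon under charge control in this ionising medium, giving 11 without passing through 10; any 10 formed is separated.

Step 1. The dioxirane may show low facial selectivity at the ring alkene, or the C7 alkoxide may open the ring epoxide instead of the side-chain epoxide.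

Further compounds
F1 | step 2 | (3R,6S)-3-bromo-2,2,6-trimethyl-6-[(1S)-4-methylcyclohex-3-en-1-yl]oxane | CC1(C)O[C@](C)([C@@H]2CC=C(C)CC2)CC[C@H]1Br
F2 | step 2 | (3R,6S)-3-bromo-2,2,6-trimethyl-6-[(1R,3S,6S)-6-methyl-7-oxabicyclo[4.1.0]heptan-3-yl]oxane | CC1(C)O[C@](C)([C@H]2CC[C@]3(C)O[C@@H]3C2)CC[C@H]1Br
F3 | step 4 | methanesulfonate of 7 at the C3' oxygen | CC1(C)O[C@](C)([C@H]2CC[C@@](C)(Br)[C@H](OS(C)(=O)=O)C2)CC[C@H]1Br
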